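The readings come from a simulation for an exercise; noise was put on by code.

**The count.** I take it that each target has used one reagent and each over-reacted product two. So with 40 mM on 20 mM, the reagent left in both phases is the starting-material charge times (target plus 2 × starting material). I count none for the protic impurity, a guess, since no run varies it.

all flasks: starting material 20 mM
- theta: reagent in the second phase 40 mM; protic impurity 5 mM; run made earlier
- flask: reagent in the second phase 40.0 mM; protic impurity 10.0 mM; time 2.5 min; volume of the second phase over the first 1.0

- theta (time / s: target / %, starting material / %): 10.0: 38, 60; 15.0: 50, 42; 20.0: 60, 29; 25.0: 66, 18; 30.0: 69, 13

(standard deviation of a reading: 1.5 percentage points)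

- target at 2.5 min, in percent of the starting material charged
- part of the starting material charged that has reacted at 2.5 min

- in the second phase: reagent in the second phase; everything else is in the first
- charges count per volume of the first phase; a concentration in a rate is the amount of a species over the volume of its own phase; every rate counts per litre of the first phase
- the numbers in the tables scatter with a standard deviation of 1.5 percentage points
- the earlier runs hold the two phases in the same ratio of volumes as the flask asked about
- no earlier run changes the charge of protic impurity; that part of a forecast is a guess

**Burn constant.** Between the first and last theta readings, starting material drops by more than target gains, so I book 16 percentage points as target lost, on a mean target of 53.5%. By the count, reagent left goes from 31.6 mM to 19.0 mM. That gives, as a reading from the scattered theta run, the burn constant, the share of target lost per second per mM of reagent left: 0.591 M⁻¹ s⁻¹.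

**Building the flask.** Take the main step by itself and the target stands at 100%. Add over-reaction at reagent held at 19.0 mM, a pseudo-first-order view: from target plus starting material at the last theta reading, 82.0%, over the further 120 s of the flask, my target falls to 21.3%. Now let reagent run down by the count, and for this reckoning treat all of that sum as target, so that reagent tracks target: the inverse of target grows by burn constant × charge × time, giving 37.9%. A straight mean of reagent gives 31.9% instead, an error of 6 points. I commit to 37.9%, with conversion near complete.

**The forecast.** It gives 49% (38% to 60%) and 99% (95% to 100%): “essentially all reagent has been delivered, so stoichiometry decides the outcome”. My target is lower than its figure.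

**The result.** The flask gives 27.8% target and >99.9% reacted.

    reagent in the reaction phase + target → over-reacted product (k = 1.63 M⁻¹ s⁻¹)
    reagent in the reaction phase → decomposed reagent (k = 0.00136 s⁻¹)
    starting material + protic impurity → quenched substrate (k = 0.321 M⁻¹ s⁻¹)
    starting material + reagent in the reaction phase → target (k = 8.51 M⁻¹ s⁻¹)
    reagent in the reaction phase ⇌ reagent in the second phase, rate k5*([reagent in the reaction phase] - [reagent in the second phase]/K5) per volume of the first phase (partition coefficient = 0.750, kL = 0.0468 s⁻¹)

Carry the burn constant to the neighbour with 25 mM of protic impurity, which holds 11.4% quenched substrate at 2.50 min against the flask's 4.95%. Taking that extra share off at the start and using the straight mean down to the neighbour's 7.67 mM of reagent left in both phases gives 29.3%. The neighbour holds 22.1% target.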